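**Retrosynthetic overview**

1. Target 28 ← 27 (four MOM ethers removed) ← chromone 18 + boronic acid 26 by rhodium-catalysed asymmetric conjugate arylation, which forms C2–C1' and sets C2 (S).
2. 18 ← lavandulyl phenol 13 by ortho-formylation, methyl ketone 16 and enaminone closure of ring C onto the only free phenol.
3. 13 ← dihydrocoumarin 8: the lactone is opened to a Weinreb amide and its carbonyl carbon becomes the isopropenyl carbon on C2'' (MeMgBr, then methylenation).
4. 8 ← sulfone 4 + aryl ester 6. Feature used: C1'' (the benzylic CH2 on C8) lies between the oxygen-bearing carbons C7 and C8a of ring A, so C8, C1'' and the C8a oxygen are a latent ortho-quinone methide, and the stereocentre C2'' is the α-carbon of an ester enolate; the annulation forms C1''–C2'' and a lactone C–O bond.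
5. Ring order: ring A is bought; a temporary lactone ring (closed in step 5, opened in step 6, it marks the future O1); ring C (step 14); ring B is attached last (step 20).

Key step: step 5

Remark: both antipodes of the triazolium salt of step 5 and of the diphosphine of step 20 are available; the antipode written is the one the usual facial models predict, and the mirror-image catalyst would be taken if a trial on a model substrate shows the opposite sense.

"(2R)-Lavandulyl" below means (2R)-5-methyl-2-(prop-1-en-2-yl)hex-4-en-1-yl.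

**Route**

Step 1
Reactants: 1 2,4,6-trihydroxybenzaldehyde
Product: 2 2-hydroxy-4,6-bis(methoxymethoxy)benzaldehyde
Conditions: MOMCl (2.2 equiv), iPr2NEt, CH2Cl2, 0 °C to rt
Reagents that add atoms: chloromethyl methyl ether, COCCl
Why: Williamson-type O-alkylation (MOM protection) in which the two non-chelated hydroxyls react while the one hydrogen-bonded to the aldehyde stays free when two equivalents are used.

Step 2
Reactants: 2 2-hydroxy-4,6-bis(methoxymethoxy)benzaldehyde
Product: 3 2-(hydroxymethyl)-3,5-bis(methoxymethoxy)phenol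
Conditions: NaBH4, THF/MeOH, 0 °C; pH 7 buffer quench; used crude
Reagents that add atoms: none
Why: Borohydride reduction of the aldehyde, run cold and quenched near neutral pH so that the electron-rich salicyl alcohol neither ionises nor is reduced further to the methyl compound.

Step 3
Reactants: 3 2-(hydroxymethyl)-3,5-bis(methoxymethoxy)phenol
Product: 4 3,5-bis(methoxymethoxy)-2-[(4-methylbenzenesulfonyl)methyl]phenol
Conditions: TolSO2Na (3 equiv), AcOH, THF/H2O, rt to 40 °C
Reagents that add atoms: sodium 4-methylbenzenesulfinate, Cc1ccc(S(=O)[O-])cc1.[Na+]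
Why: Acid-promoted SN1-type substitution in which the 2,4,6-trioxygenated benzylic alcohol ionises under weak acid and excess sulfinate captures the cation at sulfur, acetic acid being too weak to cleave the MOM acetals.

Step 4
Reactants: 5 5-methylhex-4-enoic acid
Product: 6 4-nitrophenyl 5-methylhex-4-enoate
Conditions: 4-nitrophenol, EDC·HCl, DMAP (cat.), CH2Cl2, 0 °C to rt
Reagents that add atoms: 4-nitrophenol, Oc1ccc([N+](=O)[O-])cc1
Why: Steglich-type carbodiimide esterification giving an aryl ester active enough for acyl transfer to a carbene.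

Step 5
Reactants: 4 3,5-bis(methoxymethoxy)-2-[(4-methylbenzenesulfonyl)methyl]phenol; 6 4-nitrophenyl 5-methylhex-4-enoate
Product: 8 (3R)-5,7-bis(methoxymethoxy)-3-(3-methylbut-2-en-1-yl)-3,4-dihydro-2H-chromen-2-one, via ortho-quinone methide 7 (not isolated)
Conditions: (5aS,10bR)-2-mesityl-5a,10b-dihydro-4H,6H-indeno[2,1-b][1,2,4]triazolo[4,3-d][1,4]oxazin-2-ium tetrafluoroborate (15 mol%), Cs2CO3 (2.5 equiv), 4 Å molecular sieves, THF, 0 °C to rt
Reagents that add atoms: none
Why: Cs2CO3 deprotonates the phenol of 4 and expels 4-methylbenzenesulfinate to give ortho-quinone methide 7, while the carbene from the triazolium salt adds to ester 6, loses nitrophenoxide and, after α-deprotonation of the acyl azolium, forms a catalyst-bound (Z)-azolium enolate. The enolate α-carbon (C2'') adds to the methide CH2 (C1'') in a Michael step that restores the aromatic ring A, and the phenoxide set free then attacks the acyl azolium in a 6-exo-trig lactonisation that closes the dihydropyranone ring and returns the carbene. The closest known reaction type is the carbene-catalysed formal [4+2] annulation of ortho-quinone methides made in situ with azolium enolates to 3-substituted dihydrocoumarins. The one new stereocentre, C3 of the lactone (later C2''), is set by the fused aminoindane of the carbene, which blocks one face of the enolate so that the methide carbon arrives on the open face to give 3R. The step needs enantiofacial selectivity at the enolate carbon and C-alkylation at the methide carbon: the first rests on the catalyst alone because the unsubstituted methide carbon becomes no stereocentre, the second on the gain of aromaticity, and the two further donor oxygens of ring A should restrain the methide from self-condensation. Mild carbonate at low temperature should keep the α-centre of the aryl lactone from epimerising.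

Step 6
Reactants: 8 (3R)-5,7-bis(methoxymethoxy)-3-(3-methylbut-2-en-1-yl)-3,4-dihydro-2H-chromen-2-one
Product: 9 (2R)-2-{[2-hydroxy-4,6-bis(methoxymethoxy)phenyl]methyl}-N-methoxy-N,5-dimethylhex-4-enamide
Conditions: MeNH(OMe)·HCl, AlMe3, CH2Cl2, 0 °C to rt; Rochelle salt work-up
Reagents that add atoms: N,O-dimethylhydroxylamine hydrochloride, CNOC.Cl
Why: Weinreb amidation in which the dimethylaluminium amide opens the reactive aryl lactone by acyl substitution, freeing only the oxygen that will become O1, and the weakly basic reagent should leave the α-centre untouched.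

Step 7
Reactants: 9 (2R)-2-{[2-hydroxy-4,6-bis(methoxymethoxy)phenyl]methyl}-N-methoxy-N,5-dimethylhex-4-enamide
Product: 10 (2R)-2-{[2-(tert-butyldimethylsilyloxy)-4,6-bis(methoxymethoxy)phenyl]methyl}-N-methoxy-N,5-dimethylhex-4-enamide
Conditions: TBSCl, imidazole, DMF, rt
Reagents that add atoms: tert-butyldimethylsilyl chloride, CC(C)(C)[Si](C)(C)Cl
Why: Silylation of the phenol, needed because a free phenol would close onto the ketone of step 8 to a 2-chromanol whose dehydration would erase C2'' and would also consume the titanium reagent of step 9.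

Step 8
Reactants: 10 (2R)-2-{[2-(tert-butyldimethylsilyloxy)-4,6-bis(methoxymethoxy)phenyl]methyl}-N-methoxy-N,5-dimethylhex-4-enamide
Product: 11 (3R)-3-{[2-(tert-butyldimethylsilyloxy)-4,6-bis(methoxymethoxy)phenyl]methyl}-6-methylhept-5-en-2-one
Conditions: MeMgBr, THF, 0 °C; cold aq. NH4Cl
Reagents that add atoms: methylmagnesium bromide, C[Mg]Br
Why: Weinreb ketone synthesis, in which the chelated tetrahedral intermediate prevents a second addition and a cold buffered quench protects the enolisable α-centre.

Step 9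
Reactants: 11 (3R)-3-{[2-(tert-butyldimethylsilyloxy)-4,6-bis(methoxymethoxy)phenyl]methyl}-6-methylhept-5-en-2-one
Product: 12 tert-butyl{3,5-bis(methoxymethoxy)-2-[(2R)-lavandulyl]phenoxy}dimethylsilane
Conditions: Cp2TiMe2 (3 equiv), toluene/THF, 65 °C, dark
Reagents that add atoms: dimethyltitanocene, [CH3-].[CH3-].[Ti+4].c1cc[cH-]c1.c1cc[cH-]c1
Why: Petasis methylenation through Cp2Ti=CH2 and an oxatitanacyclobutane, chosen because the non-basic reagent does not enolise the α-branched ketone, so C2'' keeps its configuration.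

Step 10
Reactants: 12 tert-butyl{3,5-bis(methoxymethoxy)-2-[(2R)-lavandulyl]phenoxy}dimethylsilane
Product: 13 3,5-bis(methoxymethoxy)-2-[(2R)-lavandulyl]phenol
Conditions: Bu4NF, THF, 0 °C
Reagents that add atoms: none
Why: Fluoride-induced cleavage of the aryl silyl ether, which leaves the MOM acetals and both alkenes alone.

Step 11
Reactants: 13 3,5-bis(methoxymethoxy)-2-[(2R)-lavandulyl]phenol
Product: 14 2-hydroxy-4,6-bis(methoxymethoxy)-3-[(2R)-lavandulyl]benzaldehyde
Conditions: MgCl2 (anhydrous), Et3N, (CH2O)n, MeCN, reflux; cold dilute citric acid work-up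
Reagents that add atoms: paraformaldehyde (as formaldehyde), C=O
Why: Magnesium-mediated ortho-formylation (Casnati–Skattebøl): the magnesium phenoxide directs formaldehyde to the only free ortho carbon and a second formaldehyde oxidises the benzylic alkoxide by hydride transfer, so the CH between the two MOM ethers, not ortho to a free hydroxyl, is not touched.

Step 12
Reactants: 14 2-hydroxy-4,6-bis(methoxymethoxy)-3-[(2R)-lavandulyl]benzaldehyde
Product: 15 2-(1-hydroxyethyl)-3,5-bis(methoxymethoxy)-6-[(2R)-lavandulyl]phenol (both carbinol epimers)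
Conditions: MeMgBr (2.5 equiv), THF, −20 to 0 °C; aq. NH4Cl; used crude
Reagents that add atoms: methylmagnesium bromide, C[Mg]Br
Why: Grignard 1,2-addition to the aldehyde after deprotonation of the phenol; the carbinol centre forms without control and is removed in step 13.

Step 13
Reactants: 15 2-(1-hydroxyethyl)-3,5-bis(methoxymethoxy)-6-[(2R)-lavandulyl]phenol
Product: 16 1-{2-hydroxy-4,6-bis(methoxymethoxy)-3-[(2R)-lavandulyl]phenyl}ethan-1-one
Conditions: MnO2 (activated, excess), CH2Cl2, rt
Reagents that add atoms: none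
Why: MnO2 oxidation of a benzylic alcohol under neutral conditions, which avoids ionisation of the electron-rich 2-hydroxybenzylic alcohol.

Step 14
Reactants: 16 1-{2-hydroxy-4,6-bis(methoxymethoxy)-3-[(2R)-lavandulyl]phenyl}ethan-1-one
Product: 18 5,7-bis(methoxymethoxy)-8-[(2R)-lavandulyl]-4H-chromen-4-one, via enaminone 17 (not isolated)
Conditions: Me2NCH(OMe)2, toluene, 90 °C; evaporate; then AcOH, toluene, 60 °C
Reagents that add atoms: N,N-dimethylformamide dimethyl acetal, COC(OC)N(C)C
Why: Condensation of the methyl ketone with the amide acetal to the enaminone, then acid-promoted 6-endo-trig oxa-Michael addition of the single free phenol and loss of dimethylamine, which closes ring C on the C8a oxygen and so places the lavandulyl group at C8.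

Step 15
Reactants: 19 isovanillin (3-hydroxy-4-methoxybenzaldehyde)
Product: 20 4-methoxy-3-(methoxymethoxy)benzaldehyde
Conditions: MOMCl, iPr2NEt, CH2Cl2, 0 °C to rt
Reagents that add atoms: chloromethyl methyl ether, COCCl
Why: MOM protection of the phenol by O-alkylation, so that the peracid of step 16 meets no free electron-rich phenol.

Step 16
Reactants: 20 4-methoxy-3-(methoxymethoxy)benzaldehyde
Product: 22 4-methoxy-3-(methoxymethoxy)phenol, via aryl formate 21 (not isolated)
Conditions: mCPBA, CH2Cl2, 0 °C to rt; aq. NaHCO3 wash; then K2CO3 (cat.), MeOH, rt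
Reagents that add atoms: 3-chloroperoxybenzoic acid, O=C(OO)c1cccc(Cl)c1
Why: Baeyer–Villiger oxidation of an electron-rich benzaldehyde (Dakin-type), with aryl migration favoured by the para methoxy group, followed by methanolysis of the formate.

Step 17
Reactants: 22 4-methoxy-3-(methoxymethoxy)phenol
Product: 23 1-methoxy-2,4-bis(methoxymethoxy)benzene
Conditions: MOMCl, iPr2NEt, CH2Cl2, 0 °C to rt
Reagents that add atoms: chloromethyl methyl ether, COCCl
Why: O-alkylation of the phenol (MOM protection).

Step 18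
Reactants: 23 1-methoxy-2,4-bis(methoxymethoxy)benzene
Product: 24 1-bromo-5-methoxy-2,4-bis(methoxymethoxy)benzene
Conditions: NBS, MeCN, 0 °C
Reagents that add atoms: N-bromosuccinimide, O=C1CCC(=O)N1Br
Why: Electrophilic aromatic bromination at the carbon para to one MOM ether and ortho to the other, the most activated and least hindered position of a 1,2,4-trialkoxybenzene.

Step 19
Reactants: 24 1-bromo-5-methoxy-2,4-bis(methoxymethoxy)benzene
Product: 26 [5-methoxy-2,4-bis(methoxymethoxy)phenyl]boronic acid, via aryllithium 25 (not isolated)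
Conditions: n-BuLi, THF, −78 °C; B(OiPr)3, −78 °C to rt; H2O, then aq. NH4Cl to pH 6
Reagents that add atoms: triisopropyl borate, CC(C)OB(OC(C)C)OC(C)C; water, O
Why: Bromine–lithium exchange, trapping of the aryllithium with the borate and hydrolysis of the boronate on work-up.

Step 20
Reactants: 18 5,7-bis(methoxymethoxy)-8-[(2R)-lavandulyl]-4H-chromen-4-one; 26 [5-methoxy-2,4-bis(methoxymethoxy)phenyl]boronic acid
Product: 27 (2S)-2-[5-methoxy-2,4-bis(methoxymethoxy)phenyl]-5,7-bis(methoxymethoxy)-8-[(2R)-lavandulyl]-2,3-dihydro-4H-chromen-4-one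
Conditions: [Rh(OH)(cod)]2 (2.5 mol%), (S)-MeO-F12-BIPHEP [(S)-6,6'-dimethoxy-2,2'-bis[bis(3,4,5-trifluorophenyl)phosphino]-1,1'-biphenyl] (5.5 mol%), 26 (3 equiv), toluene/H2O, 30 °C
Reagents that add atoms: none
Why: Rhodium-catalysed asymmetric 1,4-addition of an arylboronic acid to a chromone (Hayashi–Miyaura type): the aryl group passes from boron to rhodium, adds to C2 of the coordinated chromone and the rhodium enolate is protonated by water, the diphosphine fixing the face of C2 that is arylated (2S), while the remote C2'' has no influence and the electron-poor ligand allows a temperature at which the flavanone neither ring-opens nor reacts again.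

Step 21
Reactants: 27 (2S)-2-[5-methoxy-2,4-bis(methoxymethoxy)phenyl]-5,7-bis(methoxymethoxy)-8-[(2R)-lavandulyl]-2,3-dihydro-4H-chromen-4-one
Product: 28 (2S)-2-(2,4-dihydroxy-5-methoxyphenyl)-5,7-dihydroxy-8-[(2R)-lavandulyl]-2,3-dihydro-4H-chromen-4-one (target)
Conditions: 3 M HCl (aq)/MeOH, 45 °C, stopped at full conversion
Reagents that add atoms: none
Why: Acid-catalysed acetal exchange with methanol removes all four MOM groups, under conditions kept mild enough that the C7 hydroxyl should not add to the lavandulyl alkenes and C2 should not epimerise through the chalcone.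

**Compound list**

1 | 2,4,6-trihydroxybenzaldehyde | O=Cc1c(O)cc(O)cc1O | starting material
2 | 2-hydroxy-4,6-bis(methoxymethoxy)benzaldehyde | O=Cc1c(O)cc(OCOC)cc1OCOC | intermediate
3 | 2-(hydroxymethyl)-3,5-bis(methoxymethoxy)phenol | OCc1c(O)cc(OCOC)cc1OCOC | intermediate
4 | 3,5-bis(methoxymethoxy)-2-[(4-methylbenzenesulfonyl)methyl]phenol | Cc1ccc(S(=O)(=O)Cc2c(O)cc(OCOC)cc2OCOC)cc1 | intermediate
5 | 5-methylhex-4-enoic acid | CC(C)=CCCC(=O)O | starting material
6 | 4-nitrophenyl 5-methylhex-4-enoate | CC(C)=CCCC(=O)Oc1ccc([N+](=O)[O-])cc1 | intermediate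
7 | 3,5-bis(methoxymethoxy)-6-methylidenecyclohexa-2,4-dien-1-one (ortho-quinone methide, not isolated) | C=C1C(=O)C=C(OCOC)C=C1OCOC | intermediate
8 | (3R)-5,7-bis(methoxymethoxy)-3-(3-methylbut-2-en-1-yl)-3,4-dihydro-2H-chromen-2-one | O=C1[C@H](CC=C(C)C)Cc2c(O1)cc(OCOC)cc2OCOC | intermediate
9 | (2R)-2-{[2-hydroxy-4,6-bis(methoxymethoxy)phenyl]methyl}-N-methoxy-N,5-dimethylhex-4-enamide | CON(C)C(=O)[C@H](CC=C(C)C)Cc1c(O)cc(OCOC)cc1OCOC | intermediate
10 | (2R)-2-{[2-(tert-butyldimethylsilyloxy)-4,6-bis(methoxymethoxy)phenyl]methyl}-N-methoxy-N,5-dimethylhex-4-enamide | CON(C)C(=O)[C@H](CC=C(C)C)Cc1c(O[Si](C)(C)C(C)(C)C)cc(OCOC)cc1OCOC | intermediate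
11 | (3R)-3-{[2-(tert-butyldimethylsilyloxy)-4,6-bis(methoxymethoxy)phenyl]methyl}-6-methylhept-5-en-2-one | CC(=O)[C@H](CC=C(C)C)Cc1c(O[Si](C)(C)C(C)(C)C)cc(OCOC)cc1OCOC | intermediate
12 | tert-butyl{3,5-bis(methoxymethoxy)-2-[(2R)-5-methyl-2-(prop-1-en-2-yl)hex-4-en-1-yl]phenoxy}dimethylsilane | C=C(C)[C@H](CC=C(C)C)Cc1c(O[Si](C)(C)C(C)(C)C)cc(OCOC)cc1OCOC | intermediate
13 | 3,5-bis(methoxymethoxy)-2-[(2R)-5-methyl-2-(prop-1-en-2-yl)hex-4-en-1-yl]phenol | C=C(C)[C@H](CC=C(C)C)Cc1c(O)cc(OCOC)cc1OCOC | intermediate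
14 | 2-hydroxy-4,6-bis(methoxymethoxy)-3-[(2R)-5-methyl-2-(prop-1-en-2-yl)hex-4-en-1-yl]benzaldehyde | C=C(C)[C@H](CC=C(C)C)Cc1c(O)c(C=O)c(OCOC)cc1OCOC | intermediate
15 | 2-(1-hydroxyethyl)-3,5-bis(methoxymethoxy)-6-[(2R)-5-methyl-2-(prop-1-en-2-yl)hex-4-en-1-yl]phenol (carbinol epimers) | C=C(C)[C@H](CC=C(C)C)Cc1c(O)c(C(C)O)c(OCOC)cc1OCOC | intermediate
16 | 1-{2-hydroxy-4,6-bis(methoxymethoxy)-3-[(2R)-5-methyl-2-(prop-1-en-2-yl)hex-4-en-1-yl]phenyl}ethan-1-one | C=C(C)[C@H](CC=C(C)C)Cc1c(O)c(C(C)=O)c(OCOC)cc1OCOC | intermediate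
17 | (2E)-3-(dimethylamino)-1-{2-hydroxy-4,6-bis(methoxymethoxy)-3-[(2R)-5-methyl-2-(prop-1-en-2-yl)hex-4-en-1-yl]phenyl}prop-2-en-1-one (not isolated) | C=C(C)[C@H](CC=C(C)C)Cc1c(O)c(C(=O)/C=C/N(C)C)c(OCOC)cc1OCOC | intermediate
18 | 5,7-bis(methoxymethoxy)-8-[(2R)-5-methyl-2-(prop-1-en-2-yl)hex-4-en-1-yl]-4H-chromen-4-one | C=C(C)[C@H](CC=C(C)C)Cc1c(OCOC)cc(OCOC)c2c1occc2=O | intermediate
19 | isovanillin (3-hydroxy-4-methoxybenzaldehyde) | COc1ccc(C=O)cc1O | starting material
20 | 4-methoxy-3-(methoxymethoxy)benzaldehyde | COc1ccc(C=O)cc1OCOC | intermediate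
21 | 4-methoxy-3-(methoxymethoxy)phenyl formate (not isolated) | COc1ccc(OC=O)cc1OCOC | intermediate
22 | 4-methoxy-3-(methoxymethoxy)phenol | COc1ccc(O)cc1OCOC | intermediate
23 | 1-methoxy-2,4-bis(methoxymethoxy)benzene | COc1ccc(OCOC)cc1OCOC | intermediate
24 | 1-bromo-5-methoxy-2,4-bis(methoxymethoxy)benzene | COc1cc(Br)c(OCOC)cc1OCOC | intermediate
25 | [5-methoxy-2,4-bis(methoxymethoxy)phenyl]lithium (not isolated) | [Li]c1cc(OC)c(OCOC)cc1OCOC | intermediate
26 | [5-methoxy-2,4-bis(methoxymethoxy)phenyl]boronic acid | COc1cc(B(O)O)c(OCOC)cc1OCOC | intermediate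
27 | (2S)-2-[5-methoxy-2,4-bis(methoxymethoxy)phenyl]-5,7-bis(methoxymethoxy)-8-[(2R)-5-methyl-2-(prop-1-en-2-yl)hex-4-en-1-yl]-2,3-dihydro-4H-chromen-4-one | C=C(C)[C@H](CC=C(C)C)Cc1c(OCOC)cc(OCOC)c2c1O[C@H](c1cc(OC)c(OCOC)cc1OCOC)CC2=O | intermediate
28 | (2S)-2-(2,4-dihydroxy-5-methoxyphenyl)-5,7-dihydroxy-8-[(2R)-5-methyl-2-(prop-1-en-2-yl)hex-4-en-1-yl]-2,3-dihydro-4H-chromen-4-one | C=C(C)[C@H](CC=C(C)C)Cc1c(O)cc(O)c2c1O[C@H](c1cc(OC)c(O)cc1O)CC2=O | target

**Step count and risks**

Total: 21 steps. Longest linear sequence: 15 steps (from 1 through steps 1–3, 5–14, 20 and 21).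

Steps most likely to fail:

- **Step 5.** The methide may oligomerise before the C–C bond forms, facial control at the enolate carbon may be incomplete, or the carbonate may epimerise the α-centre of the aryl lactone. The fallback sets out from 2 and returns at 8, with an auxiliary-controlled alkylation in place of the annulation.
  - Aldehyde 2 would be silylated (TBSCl, imidazole, DMF) to 2-(tert-butyldimethylsilyloxy)-4,6-bis(methoxymethoxy)benzaldehyde F1.
  - A Horner–Wadsworth–Emmons reaction with diethyl {2-[(4R)-4-benzyl-2-oxo-1,3-oxazolidin-3-yl]-2-oxoethyl}phosphonate (LiCl, iPr2NEt, MeCN) should give the (E)-N-cinnamoyl oxazolidinone F2.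
  - Hydrogenation (H2, Pd/C, EtOAc) should give the saturated imide F3.
  - Evans alkylation (NaN(SiMe3)2, THF, −78 °C, prenyl bromide) should give the (2R)-prenylated imide F4, the benzyl group of the (4R)-auxiliary shielding one face of the chelated (Z)-enolate.
  - Bu4NF buffered with AcOH would free the phenoxide, which lactonises onto the imide carbonyl and expels the auxiliary to give 8.

- **Step 20.** The electron-rich, ortho-alkoxy arylboronic acid may protodeboronate faster than it transmetalates, insertion may be slowed by the ortho substituent, or facial selectivity at C2 may be poor. The fallback sets out from 16 and 24 and returns at 27, closing ring C by oxa-Michael addition in place of conjugate arylation.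
  - Bromide 24 would be lithiated (n-BuLi, THF, −78 °C, through 25) and formylated with DMF to 5-methoxy-2,4-bis(methoxymethoxy)benzaldehyde F5.
  - Claisen–Schmidt condensation with 16 (KOH, EtOH) should give the 2'-hydroxychalcone F6.
  - NaOAc in refluxing EtOH should cyclise the single free phenol onto the enone to give 27 together with its C2 epimer F7.
  - Because C2'' is fixed the two are diastereomers and would be separated by preparative HPLC, with F7 returned to the base-mediated equilibration through F6.

- **Step 3.** Under acid the benzylic cation may be attacked by the electron-rich ring of a second molecule (self-condensation) instead of by sulfinate, and the MOM acetals may be partly lost. The fallback sets out from 2 and returns at 4, with no acid and no salicyl alcohol.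
  - Reductive amination (Me2NH, NaBH(OAc)3, ClCH2CH2Cl) should give the Mannich base 2-[(dimethylamino)methyl]-3,5-bis(methoxymethoxy)phenol F8.
  - MeI in acetone should give the trimethylammonium iodide F9.
  - TolSO2Na with NaHCO3 in MeCN/H2O should release ortho-quinone methide 7 by loss of trimethylamine, and the sulfinate traps it to give 4.

**Further compounds**

F1 | step 5 | 2-(tert-butyldimethylsilyloxy)-4,6-bis(methoxymethoxy)benzaldehyde | O=Cc1c(O[Si](C)(C)C(C)(C)C)cc(OCOC)cc1OCOC
F2 | step 5 | (4R)-4-benzyl-3-{(2E)-3-[2-(tert-butyldimethylsilyloxy)-4,6-bis(methoxymethoxy)phenyl]prop-2-enoyl}-1,3-oxazolidin-2-one | O=C1OC[C@@H](Cc2ccccc2)N1C(=O)/C=C/c1c(O[Si](C)(C)C(C)(C)C)cc(OCOC)cc1OCOC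
F3 | step 5 | (4R)-4-benzyl-3-{3-[2-(tert-butyldimethylsilyloxy)-4,6-bis(methoxymethoxy)phenyl]propanoyl}-1,3-oxazolidin-2-one | O=C1OC[C@@H](Cc2ccccc2)N1C(=O)CCc1c(O[Si](C)(C)C(C)(C)C)cc(OCOC)cc1OCOC
F4 | step 5 | (4R)-4-benzyl-3-[(2R)-2-{[2-(tert-butyldimethylsilyloxy)-4,6-bis(methoxymethoxy)phenyl]methyl}-5-methylhex-4-enoyl]-1,3-oxazolidin-2-one | O=C1OC[C@@H](Cc2ccccc2)N1C(=O)[C@H](CC=C(C)C)Cc1c(O[Si](C)(C)C(C)(C)C)cc(OCOC)cc1OCOC
F5 | step 20 | 5-methoxy-2,4-bis(methoxymethoxy)benzaldehyde | COc1cc(C=O)c(OCOC)cc1OCOC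
F6 | step 20 | (2E)-1-{2-hydroxy-4,6-bis(methoxymethoxy)-3-[(2R)-5-methyl-2-(prop-1-en-2-yl)hex-4-en-1-yl]phenyl}-3-[5-methoxy-2,4-bis(methoxymethoxy)phenyl]prop-2-en-1-one | C=C(C)[C@H](CC=C(C)C)Cc1c(O)c(C(=O)/C=C/c2cc(OC)c(OCOC)cc2OCOC)c(OCOC)cc1OCOC
F7 | step 20 | (2R)-2-[5-methoxy-2,4-bis(methoxymethoxy)phenyl]-5,7-bis(methoxymethoxy)-8-[(2R)-5-methyl-2-(prop-1-en-2-yl)hex-4-en-1-yl]-2,3-dihydro-4H-chromen-4-one | C=C(C)[C@H](CC=C(C)C)Cc1c(OCOC)cc(OCOC)c2c1O[C@@H](c1cc(OC)c(OCOC)cc1OCOC)CC2=O
F8 | step 3 | 2-[(dimethylamino)methyl]-3,5-bis(methoxymethoxy)phenol | CN(C)Cc1c(O)cc(OCOC)cc1OCOC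
F9 | step 3 | {[2-hydroxy-4,6-bis(methoxymethoxy)phenyl]methyl}trimethylazanium iodide | C[N+](C)(C)Cc1c(O)cc(OCOC)cc1OCOC.[I-]
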